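(All runs are simulated with constants of no real substance, and the scatter is random.)

The easy step is a division. One first nucleophile enters each target, so the charge of first nucleophile caps the target. In midnight the target ceiling, charged c(first nucleophile) over charged c(starting material), is 10.8% of the starting material charged: the yield that the first nucleophile allows as limiting reagent.

| flask | starting material | first nucleophile | second nucleophile | remark | time |
|---|---|---|---|---|---|
| dusk | 0.12 M | 0.14 M | 0.24 M | run made earlier |  |
| midnight | 1.3 M | 0.14 M | 0.24 M | run made earlier |  |
| theta | 0.20 M | 0.140 M | 0.240 M |  | 80 min |
| gamma | 0.40 M | 0.140 M | 0.240 M |  | 80 min |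
| delta | 0.80 M | 0.140 M | 0.240 M |  | 80 min |
| epsilon | 1.5 M | 0.140 M | 0.240 M |  | 80 min |

| run | time / min | target / % | other capture product / % |
|---|---|---|---|
| dusk | 12.0 | 16.5 | 51.4 |
| dusk | 25.0 | 22.3 | 64.8 |
| dusk | 30.0 | 22.8 | 67.7 |
| dusk | 50.0 | 21.8 | 70.3 |
| dusk | 60.0 | 20.8 | 70.0 |
| midnight | 5.00 | 10.7 | 18.8 |
| midnight | 15.0 | 9.6 | 19.0 |
| midnight | 25.0 | 9.9 | 17.9 |
| midnight | 40.0 | 8.7 | 18.4 |
| midnight | 60.0 | 9.1 | 18.2 |

(readings scatter by 0.5 percentage points)

- candidate steps: starting material -> intermediate; intermediate -> solvolysis product; target -> over-reaction product; first nucleophile + intermediate -> target; second nucleophile + intermediate -> other capture product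
- "hardly changes" means that all values lie within two and a half points (for a concentration: within two and a half percent of the largest)

- share of target in all that became target or other capture product or solvolysis product or over-reaction product for theta, gamma, delta, epsilon, in this order
- how the row runs (falls, then rises / falls all the way / rises, then falls / rises all the way / hardly changes)

Read down the midnight table. Target stands at 10.7% after 5.00 min, level with the ceiling, and reads 9.1% after 60.0 min, so it is formed early and then leaks slowly. Read across: other capture product stays near 18.8%, level with its own ceiling of 18.5%.

The dusk table reads differently. Its ceiling is 117%, yet target reads 22.8% after 30.0 min, far below it, while other capture product reads 67.7%, so in dusk the two nucleophiles share the intermediate.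

The same division gives 70.0% for theta and 35.0% for gamma, both above that dusk reading. Delta gets 17.5% and epsilon 9.33%, both below it. The reckoning here commits to this much: delta and epsilon stand under those ceilings, and the row falls between them.

The forecast gives 20.4%, 23.4%, 13.4% and 7.1%, a row that rises, then falls, and it reads the midnight plateaus thus: “both nucleophiles are used up stoichiometrically”. Its delta and epsilon values lie under the ceilings.

The simulation gives 20.5%, 23.5%, 13.4% and 7.08%: the row rises, then falls, turning at 0.42 M. That turn stands higher than the 0.20 M of theta, with gamma over theta by 3 percentage points; a run that showed gamma under theta would prove the forecast's shape wrong.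

    starting material → intermediate (k = 0.00181 s⁻¹)
    intermediate → solvolysis product (k = 0.321 s⁻¹)
    target → over-reaction product (k = 5.89 × 10⁻⁵ s⁻¹)
    first nucleophile + intermediate → target (k = 13.2 M⁻¹ s⁻¹)
    second nucleophile + intermediate → other capture product (k = 23.5 M⁻¹ s⁻¹)

In theta the half-life of starting material, 6.4 min, is shorter than the 200 min of target, and after 80.0 min that flask holds 0.0169% starting material, 20.5% target and 5.76% over-reaction product. In delta, with 0% of the first nucleophile left, target and over-reaction product sum to 17.5% against a ceiling of 17.5%, and in epsilon to 9.33% against 9.33%.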